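**Plan**

- Retrosynthetic cuts, in order: C15 acid and C3 alcohol adjustments; the C3–C4 bond of ring A (an aldehyde C–H added across a 1,1-disubstituted alkene); the C9–C11 bond (alkyllithium plus enone carbonyl, with 1,3-transposition of oxygen); the C10–C1 and C10–C20 bonds (two enolate alkylations).
- Enabling feature: ring B (C5–C10 with the C8 methyl and the 7,8-alkene) together with C4, C18 and C19 is the complete ten-carbon skeleton of carvone. Ring A carries its C3 oxygen next to a quaternary C4 whose equatorial methyl can be the protonated terminus of an alkene, so C3–C4 is a hydroacylation bond.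
- Forward: (S)-carvone → C10 made quaternary (methyl, then allyl) → side chain joined at C9 and the enone turned into a C7 enol triflate → isopropenyl to 2-(acetoxymethyl)vinyl and allyl to a propanal arm → ring A closed last → enol triflate reduced, C3 ketone reduced, C15 oxidised.
- Stereochemistry: C5 from (S)-carvone; C10 by alkylation anti to the C5 substituent; C9 by axial protonation in the dissolving-metal reduction; C4 in the ring closure; C3 by equatorial hydride delivery; C13 from methyl hydrogen (R)-3-methylglutarate.

Key step: step 14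

Remark: the structure is read as (3S,4R,5S,9R,10S,13R), with the 3-OH axial and anti to the axial CH2OAc on C4 (C19, cis to the C10 methyl C20) and the C4 methyl (C18) equatorial; labdane numbering is used throughout.

**Route**

Step 1
Reactants: 1 methyl hydrogen (R)-3-methylglutarate
Product: 2 methyl (3R)-5-hydroxy-3-methylpentanoate
Conditions: BH3·SMe2, THF, 0 °C → rt; H2O
Reagents that add atoms: none
Why: Borane reduces the free carboxylic acid through its acyloxyborane much faster than the methyl ester (chemoselective borane reduction), and the stereocentre is not touched.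

Step 2
Reactants: 2 methyl (3R)-5-hydroxy-3-methylpentanoate
Product: 3 methyl (3S)-5-iodo-3-methylpentanoate
Conditions: I2, PPh3, imidazole, CH2Cl2, 0 °C → rt
Reagents that add atoms: iodine, II
Why: Appel-type iodination of the primary alcohol (alkoxyphosphonium ion displaced by iodide) is routine and remote from the stereocentre, whose descriptor changes only through the priority rules.

Step 3
Reactants: 3 methyl (3S)-5-iodo-3-methylpentanoate
Product: 4 (3S)-5-iodo-3-methylpentan-1-ol
Conditions: i-Bu2AlH (2.2 equiv), CH2Cl2, −78 → 0 °C; H2O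
Reagents that add atoms: none
Why: Aluminium hydride reduction of the ester to the primary alcohol should proceed at low temperature without reducing the primary alkyl iodide.

Step 4
Reactants: 4 (3S)-5-iodo-3-methylpentan-1-ol
Product: 5 tert-butyl{[(3S)-5-iodo-3-methylpentyl]oxy}dimethylsilane
Conditions: t-BuMe2SiCl, imidazole, CH2Cl2, 0 °C → rt
Reagents that add atoms: tert-butyldimethylsilyl chloride, CC(C)(C)[Si](C)(C)Cl
Why: Standard silylation of the primary alcohol masks C15 for the organolithium, chromium and dissolving-metal steps that follow.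

Step 5
Reactants: 6 (S)-(+)-carvone
Product: 8 (5S)-6-methylcarvone (C6 epimers), via lithium dienolate 7 (not isolated)
Conditions: LiN(i-Pr)2, THF, −78 °C; MeI, −78 → 0 °C
Reagents that add atoms: iodomethane, CI
Why: Kinetic deprotonation at the saturated α-carbon gives the cross-conjugated dienolate, which is C-methylated (enolate alkylation); the new centre is planarised again in step 6, so its configuration does not matter.

Step 6
Reactants: 8 (5S)-6-methylcarvone (C6 epimers)
Product: 10 (5R,6R)-6-allyl-2,6-dimethyl-5-(prop-1-en-2-yl)cyclohex-2-en-1-one, via tetrasubstituted lithium enolate 9 (not isolated)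
Conditions: LiN(i-Pr)2, THF, −78 °C; allyl bromide, −78 → 0 °C
Reagents that add atoms: allyl bromide, C=CCBr
Why: Enolate alkylation under 1,2-induction: allyl bromide should enter anti to the adjacent isopropenyl group, so the allyl group (C1–C3) ends trans and the methyl (C20) cis to C4, which fixes C10 and the later trans ring fusion.

Step 7
Reactants: 5 tert-butyl{[(3S)-5-iodo-3-methylpentyl]oxy}dimethylsilane, 10 (5R,6R)-6-allyl-2,6-dimethyl-5-(prop-1-en-2-yl)cyclohex-2-en-1-one
Product: 12 tertiary allylic alcohol from 1,2-addition at C9 (carbinol epimers), via primary alkyllithium 11 (not isolated)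
Conditions: 5, t-BuLi (2.0 equiv), Et2O/pentane, −78 °C; then 10, THF, −78 → −20 °C; H2O
Reagents that add atoms: none
Why: Iodine–lithium exchange gives the primary alkyllithium, which should add 1,2 to the enone carbonyl, which cannot be enolised at the quaternary α-carbon (organolithium addition); the carbinol configuration is erased in step 8.

Step 8
Reactants: 12 tertiary allylic alcohol from 1,2-addition at C9 (carbinol epimers)
Product: 13 (4R,5R)-4-allyl-3-[(3R)-5-(tert-butyldimethylsilyloxy)-3-methylpentyl]-2,4-dimethyl-5-(prop-1-en-2-yl)cyclohex-2-en-1-one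
Conditions: pyridinium chlorochromate [C5H5NH][CrO3Cl], 4 Å molecular sieves, CH2Cl2, rt
Reagents that add atoms: pyridinium chlorochromate (supplies the carbonyl oxygen), [O-][Cr](=O)(=O)Cl.c1cc[nH+]cc1
Why: Oxidative 1,3-transposition of a tertiary allylic alcohol: the chromate ester undergoes a [3,3] shift and is oxidised, moving oxygen from C9 to C7 and leaving the side chain on the alkene carbon C9.

Step 9
Reactants: 13 (4R,5R)-4-allyl-3-[(3R)-5-(tert-butyldimethylsilyloxy)-3-methylpentyl]-2,4-dimethyl-5-(prop-1-en-2-yl)cyclohex-2-en-1-one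
Product: 15 (3S,4R,5R)-4-allyl-3-[(3R)-5-(tert-butyldimethylsilyloxy)-3-methylpentyl]-2,4-dimethyl-5-(prop-1-en-2-yl)cyclohex-1-en-1-yl triflate, via lithium enolate 14 (not isolated)
Conditions: Li (2.2 equiv), t-BuOH (1.0 equiv), NH3(l)/THF, −78 °C; NH3 evaporated; PhNTf2, THF, −78 °C → rt
Reagents that add atoms: N-phenylbis(trifluoromethanesulfonimide), O=S(=O)(N(c1ccccc1)S(=O)(=O)C(F)(F)F)C(F)(F)F
Why: Birch-type conjugate reduction followed by O-sulfonylation of the regiodefined enolate (reductive enol triflation): the C9 carbanion should be protonated axially, anti to the axial C10 methyl, which puts 9-H on the face of 5-H and the side chain equatorial, and the enol triflate stores the 7,8-alkene in an electron-poor form.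

Step 10
Reactants: 15 (3S,4R,5R)-4-allyl-3-[(3R)-5-(tert-butyldimethylsilyloxy)-3-methylpentyl]-2,4-dimethyl-5-(prop-1-en-2-yl)cyclohex-1-en-1-yl triflate
Product: 16 allylic chloride (15 with the C5 substituent changed to 3-chloroprop-1-en-2-yl)
Conditions: Ca(OCl)2, CO2 (solid), CH2Cl2/H2O, 0 °C
Reagents that add atoms: calcium hypochlorite, [Ca+2].[O-]Cl.[O-]Cl
Why: Ene-type allylic chlorination by hypochlorous acid should take place at the most electron-rich 1,1-disubstituted alkene, since the enol triflate alkene is deactivated and the monosubstituted allyl group reacts more slowly.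

Step 11
Reactants: 16 allylic chloride (15 with the C5 substituent changed to 3-chloroprop-1-en-2-yl)
Product: 17 allylic acetate (15 with the C5 substituent changed to 3-acetoxyprop-1-en-2-yl)
Conditions: KOAc, 18-crown-6 (cat.), DMF, 50 °C
Reagents that add atoms: potassium acetate, CC(=O)[O-].[K+]
Why: SN2 displacement of a primary allylic chloride by acetate installs the C19 oxygen in its final form while the enol triflate and silyl ether are inert.

Step 12
Reactants: 17 allylic acetate (15 with the C5 substituent changed to 3-acetoxyprop-1-en-2-yl)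
Product: 19 primary alcohol (17 with the C10 allyl group changed to 3-hydroxypropyl), via alkyl(disiamyl)borane 18 (not isolated)
Conditions: (Me2CHCHMe)2BH (disiamylborane, preformed), THF, 0 °C; then 30% H2O2, aq. NaOAc, 0 °C → rt
Reagents that add atoms: hydrogen peroxide, OO
Why: Anti-Markovnikov hydroboration–oxidation: the bulky dialkylborane should select the monosubstituted alkene over the 1,1-disubstituted, inductively deactivated acetoxymethyl alkene and the tetrasubstituted enol triflate, and buffered oxidation spares the acetate.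

Step 13
Reactants: 19 primary alcohol (17 with the C10 allyl group changed to 3-hydroxypropyl)
Product: 20 aldehyde (17 with the C10 allyl group changed to 3-oxopropyl)
Conditions: DMP (1,1,1-triacetoxy-1,1-dihydro-1,2-benziodoxol-3(1H)-one), CH2Cl2, 0 °C → rt
Reagents that add atoms: none
Why: Periodinane oxidation of a primary alcohol to the aldehyde is non-basic and should leave acetate, silyl ether and enol triflate untouched.

Step 14
Reactants: 20 aldehyde (17 with the C10 allyl group changed to 3-oxopropyl)
Product: 21 19-acetoxy-15-(tert-butyldimethylsilyloxy)-3-oxolabd-7-en-7-yl triflate (trans-decalin; C4 methyl equatorial; C4 CH2OAc axial and cis to the C10 methyl)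
Conditions: 2-mesityl-6,7-dihydro-5H-pyrrolo[2,1-c][1,2,4]triazol-2-ium chloride (20 mol %), DBU (20 mol %), 1,4-dioxane (0.02 M), 100 °C
Reagents that add atoms: none
Why: Proposed new method: the triazolylidene adds to the C3 aldehyde to give the hydroxy-enamine acyl anion equivalent, whose O–H proton passes to the alkene terminus (C18) while C3 bonds to the internal carbon C4 in a concerted, asynchronous five-centre (Conia-ene-like) transition state, and loss of the carbene from the tetrahedral adduct releases the C3 ketone. The closest known reaction type is the carbene-catalysed intramolecular hydroacylation of unactivated 1,1-disubstituted alkenes by aromatic aldehydes through heteroatom tethers, which gives cyclic ketones with α-quaternary centres; the aliphatic aldehyde and the all-carbon tether are the untested part. Ring A closes 6-exo-trig at C4, and the trans ring fusion is already fixed by C5 and C10. The new stereocentre C4 should be set by a chair transition state in which the bulky azolium-bearing substituent on C3 is equatorial, so the enol O–H is axial on the face of 5-H and can reach only the pseudo-equatorial alkene terminus: C18 becomes the equatorial methyl and the bystander CH2OAc becomes axial, cis to the C10 methyl. The step needs chemoselectivity for the 1,1-disubstituted alkene over the ring B alkene and for cyclisation over aldehyde self-condensation, which the electron-poor tetrasubstituted enol triflate and high dilution should secure.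

Step 15
Reactants: 21 19-acetoxy-15-(tert-butyldimethylsilyloxy)-3-oxolabd-7-en-7-yl triflate
Product: 22 19-acetoxy-15-(tert-butyldimethylsilyloxy)labd-7-en-3-one
Conditions: Pd(OAc)2 (5 mol %), PPh3 (10 mol %), HCO2H, n-Bu3N, DMF, 60 °C
Reagents that add atoms: none
Why: Palladium-catalysed formate reduction of an enol triflate (oxidative addition to zerovalent palladium, formate decarboxylation, reductive elimination) should give the 7,8-alkene regiospecifically, and the acetate is now neopentyl and no longer allylic.

Step 16
Reactants: 22 19-acetoxy-15-(tert-butyldimethylsilyloxy)labd-7-en-3-one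
Product: 23 (3S)-19-acetoxy-15-(tert-butyldimethylsilyloxy)labd-7-en-3-ol (axial 3-OH)
Conditions: LiBH(s-Bu)3 (L-Selectride), THF, −78 °C; H2O
Reagents that add atoms: none
Why: Diastereoselective ketone reduction: the hindered trialkylborohydride should attack the C3 ketone from the equatorial direction, as with 4,4-disubstituted 3-oxo terpenoids, to give the axial alcohol, and the acetate cannot migrate because O3 and C19 are anti.

Step 17
Reactants: 23 (3S)-19-acetoxy-15-(tert-butyldimethylsilyloxy)labd-7-en-3-ol (axial 3-OH)
Product: 24 (3S)-19-acetoxylabd-7-ene-3,15-diol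
Conditions: HF·pyridine, pyridine/THF, 0 °C → rt
Reagents that add atoms: none
Why: Fluoride cleavage of the primary silyl ether under buffered acidic conditions should leave the acetate and the trisubstituted alkene unchanged.

Step 18
Reactants: 24 (3S)-19-acetoxylabd-7-ene-3,15-diol
Product: 25 (3S,4R,5S,9R,10S,13R)-19-acetoxy-3-hydroxylabd-7-en-15-oic acid (CNP0218903.1)
Conditions: TEMPO (20 mol %), PhI(OAc)2 (2.5 equiv), MeCN/H2O 1:1, rt
Reagents that add atoms: water, O
Why: Oxoammonium-mediated oxidation takes the primary alcohol through the aldehyde hydrate to the acid, and should spare the hindered axial secondary alcohol flanked by the quaternary C4 and the trisubstituted alkene.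

**Compound list**

1 | methyl hydrogen (R)-3-methylglutarate [(3R)-5-methoxy-3-methyl-5-oxopentanoic acid] | OC(=O)C[C@@H](C)CC(=O)OC | starting material
2 | methyl (3R)-5-hydroxy-3-methylpentanoate | OCC[C@@H](C)CC(=O)OC | intermediate
3 | methyl (3S)-5-iodo-3-methylpentanoate | ICC[C@@H](C)CC(=O)OC | intermediate
4 | (3S)-5-iodo-3-methylpentan-1-ol | ICC[C@@H](C)CCO | intermediate
5 | tert-butyl{[(3S)-5-iodo-3-methylpentyl]oxy}dimethylsilane | ICC[C@@H](C)CCO[Si](C)(C)C(C)(C)C | intermediate
6 | (S)-(+)-carvone | CC1=CC[C@@H](CC1=O)C(C)=C | starting material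
7 | lithium cross-conjugated dienolate of carvone | CC1=CC[C@@H](C=C1O[Li])C(C)=C | intermediate
8 | (5S)-6-methylcarvone, C6 epimers | C=C(C)[C@H]1CC=C(C)C(=O)C1C | intermediate
9 | tetrasubstituted lithium enolate of 6-methylcarvone | C=C(C)[C@H]1CC=C(C)C(O[Li])=C1C | intermediate
10 | (5R,6R)-6-allyl-2,6-dimethyl-5-(prop-1-en-2-yl)cyclohex-2-en-1-one (allyl trans to isopropenyl) | C=C(C)[C@H]1CC=C(C)C(=O)[C@]1(C)CC=C | intermediate
11 | [(3R)-5-(tert-butyldimethylsilyloxy)-3-methylpentyl]lithium | [Li]CC[C@@H](C)CCO[Si](C)(C)C(C)(C)C | intermediate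
12 | 6-allyl-1-[(3R)-5-(tert-butyldimethylsilyloxy)-3-methylpentyl]-2,6-dimethyl-5-(prop-1-en-2-yl)cyclohex-2-en-1-ol, carbinol epimers, ring centres as in 10 | C=C(C)[C@H]1CC=C(C)C(O)(CC[C@@H](C)CCO[Si](C)(C)C(C)(C)C)[C@]1(C)CC=C | intermediate
13 | (4R,5R)-4-allyl-3-[(3R)-5-(tert-butyldimethylsilyloxy)-3-methylpentyl]-2,4-dimethyl-5-(prop-1-en-2-yl)cyclohex-2-en-1-one | C=C(C)[C@H]1CC(=O)C(C)=C(CC[C@@H](C)CCO[Si](C)(C)C(C)(C)C)[C@]1(C)CC=C | intermediate
14 | lithium enolate from conjugate reduction of 13 (C7–OLi, 7,8-alkene, 9-H on the face of 5-H) | C=C(C)[C@H]1CC(O[Li])=C(C)[C@@H](CC[C@@H](C)CCO[Si](C)(C)C(C)(C)C)[C@]1(C)CC=C | intermediate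
15 | (3S,4R,5R)-4-allyl-3-[(3R)-5-(tert-butyldimethylsilyloxy)-3-methylpentyl]-2,4-dimethyl-5-(prop-1-en-2-yl)cyclohex-1-en-1-yl triflate | C=C(C)[C@H]1CC(OS(=O)(=O)C(F)(F)F)=C(C)[C@@H](CC[C@@H](C)CCO[Si](C)(C)C(C)(C)C)[C@]1(C)CC=C | intermediate
16 | allylic chloride: 15 with 3-chloroprop-1-en-2-yl on C5 | C=C(CCl)[C@H]1CC(OS(=O)(=O)C(F)(F)F)=C(C)[C@@H](CC[C@@H](C)CCO[Si](C)(C)C(C)(C)C)[C@]1(C)CC=C | intermediate
17 | allylic acetate: 15 with 3-acetoxyprop-1-en-2-yl on C5 | C=C(COC(C)=O)[C@H]1CC(OS(=O)(=O)C(F)(F)F)=C(C)[C@@H](CC[C@@H](C)CCO[Si](C)(C)C(C)(C)C)[C@]1(C)CC=C | intermediate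
18 | alkyl(disiamyl)borane from hydroboration of the allyl group of 17 | C=C(COC(C)=O)[C@H]1CC(OS(=O)(=O)C(F)(F)F)=C(C)[C@@H](CC[C@@H](C)CCO[Si](C)(C)C(C)(C)C)[C@]1(C)CCCB(C(C)C(C)C)C(C)C(C)C | intermediate
19 | primary alcohol: 17 with 3-hydroxypropyl on C10 | C=C(COC(C)=O)[C@H]1CC(OS(=O)(=O)C(F)(F)F)=C(C)[C@@H](CC[C@@H](C)CCO[Si](C)(C)C(C)(C)C)[C@]1(C)CCCO | intermediate
20 | aldehyde: 17 with 3-oxopropyl on C10 | C=C(COC(C)=O)[C@H]1CC(OS(=O)(=O)C(F)(F)F)=C(C)[C@@H](CC[C@@H](C)CCO[Si](C)(C)C(C)(C)C)[C@]1(C)CCC=O | intermediate
21 | 19-acetoxy-15-(tert-butyldimethylsilyloxy)-3-oxolabd-7-en-7-yl triflate; C4, C5, C9, C10, C13 as in 25 | CC(=O)OC[C@@]1(C)[C@H]2CC(OS(=O)(=O)C(F)(F)F)=C(C)[C@@H](CC[C@@H](C)CCO[Si](C)(C)C(C)(C)C)[C@]2(C)CCC1=O | intermediate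
22 | 19-acetoxy-15-(tert-butyldimethylsilyloxy)labd-7-en-3-one; stereocentres as in 25 | CC(=O)OC[C@@]1(C)[C@H]2CC=C(C)[C@@H](CC[C@@H](C)CCO[Si](C)(C)C(C)(C)C)[C@]2(C)CCC1=O | intermediate
23 | (3S)-19-acetoxy-15-(tert-butyldimethylsilyloxy)labd-7-en-3-ol, axial 3-OH; other centres as in 25 | CC(=O)OC[C@@]1(C)[C@H]2CC=C(C)[C@@H](CC[C@@H](C)CCO[Si](C)(C)C(C)(C)C)[C@]2(C)CC[C@@H]1O | intermediate
24 | (3S)-19-acetoxylabd-7-ene-3,15-diol; other centres as in 25 | CC(=O)OC[C@@]1(C)[C@H]2CC=C(C)[C@@H](CC[C@@H](C)CCO)[C@]2(C)CC[C@@H]1O | intermediate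
25 | (3S,4R,5S,9R,10S,13R)-19-acetoxy-3-hydroxylabd-7-en-15-oic acid (CNP0218903.1) | CC(=O)OC[C@@]1(C)[C@H]2CC=C(C)[C@@H](CC[C@@H](C)CC(=O)O)[C@]2(C)CC[C@@H]1O | target

**Step count and risks**

Total steps: 18. Longest linear sequence: 16 steps (steps 1–4, then 7–18); the branch from carvone is 14 steps.

Steps most likely to fail:

1. Step 14 (Proposed new method). The carbene-bound acyl anion equivalent of an aliphatic aldehyde may not engage the unactivated alkene, so that aldehyde self-condensation or enolisation takes over, or the chair preference that sets C4 may erode. The fallback uses known chemistry and sets out from aldehyde 20. Condensation with NH2OH·HCl in pyridine should give the oxime F1. Aqueous NaOCl in CH2Cl2 should convert it into the nitrile oxide F2, which should close ring A by intramolecular nitrile oxide–alkene cycloaddition to the fused isoxazoline F3. In F3 the oxygen-bound CH2 is held in the plane of the C3=N bond and so should be equatorial, with the acetoxymethyl group axial. Mo(CO)6 in wet MeCN should cleave the N–O bond and hydrolyse the imine to the β-hydroxy ketone F4. The surplus primary hydroxyl is then removed by Barton–McCombie deoxygenation: PhOC(S)Cl and pyridine should give the O-phenyl thionocarbonate F5, and Bu3SnH with AIBN, kept concentrated in toluene at 110 °C to outrun 1,2-acyl shift, should give the equatorial methyl. This comes back to the route at ketone 21.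

2. Step 9. Protonation of the C9 carbanion may leak to the wrong face, or O-sulfonylation of the hindered tetrasubstituted enolate may be incomplete in the presence of lithium alkoxide. The fallback sets out from enone 13 and replaces electron transfer by hydrometalation. Copper hydride conjugate reduction with [1,3-bis(2,6-diisopropylphenyl)imidazol-2-ylidene]CuCl (5 mol %), NaOt-Bu and PhMe2SiH in toluene should deliver hydride to C9 from the face anti to the axial C10 methyl and give the dimethylphenylsilyl enol ether F6. MeLi in THF at 0 °C should then release the alkoxide-free lithium enolate 14, where the fallback comes back to the route for triflation to 15.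

3. Step 10. Electrophilic chlorine may lose selectivity: reaction at the allyl group, hydrogen abstraction from C5 instead of the methyl group, or double chlorination. The fallback sets out from 15 and oxidises the C–H bond directly. SeO2 (cat.) with t-BuOOH in CH2Cl2 should hydroxylate the isopropenyl methyl by an ene reaction and [2,3]-sigmatropic shift to give the allylic alcohol F7. Acetylation with Ac2O and pyridine should then give 17, where it comes back to the route.

**Further compounds**

F1 | step 14 | oxime of aldehyde 20 | C=C(COC(C)=O)[C@H]1CC(OS(=O)(=O)C(F)(F)F)=C(C)[C@@H](CC[C@@H](C)CCO[Si](C)(C)C(C)(C)C)[C@]1(C)CCC=NO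
F2 | step 14 | nitrile oxide from F1 | C=C(COC(C)=O)[C@H]1CC(OS(=O)(=O)C(F)(F)F)=C(C)[C@@H](CC[C@@H](C)CCO[Si](C)(C)C(C)(C)C)[C@]1(C)CCC#[N+][O-]
F3 | step 14 | ring-A-fused isoxazoline (C3=N–O–CH2–C4; CH2OAc axial on C4) | CC(=O)OC[C@@]1(CO3)[C@H]2CC(OS(=O)(=O)C(F)(F)F)=C(C)[C@@H](CC[C@@H](C)CCO[Si](C)(C)C(C)(C)C)[C@]2(C)CCC1=N3
F4 | step 14 | β-hydroxy ketone: 21 with the equatorial C4 methyl replaced by CH2OH | CC(=O)OC[C@@]1(CO)[C@H]2CC(OS(=O)(=O)C(F)(F)F)=C(C)[C@@H](CC[C@@H](C)CCO[Si](C)(C)C(C)(C)C)[C@]2(C)CCC1=O
F5 | step 14 | O-phenyl thionocarbonate of F4 | CC(=O)OC[C@@]1(COC(=S)Oc3ccccc3)[C@H]2CC(OS(=O)(=O)C(F)(F)F)=C(C)[C@@H](CC[C@@H](C)CCO[Si](C)(C)C(C)(C)C)[C@]2(C)CCC1=O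
F6 | step 9 | dimethylphenylsilyl enol ether corresponding to enolate 14 | C=C(C)[C@H]1CC(O[Si](C)(C)c2ccccc2)=C(C)[C@@H](CC[C@@H](C)CCO[Si](C)(C)C(C)(C)C)[C@]1(C)CC=C
F7 | step 10 | allylic alcohol: 15 with 3-hydroxyprop-1-en-2-yl on C5 | C=C(CO)[C@H]1CC(OS(=O)(=O)C(F)(F)F)=C(C)[C@@H](CC[C@@H](C)CCO[Si](C)(C)C(C)(C)C)[C@]1(C)CC=C
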